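## Retrosynthetic overview

1. Target 12 ⇐ one-pot biaryl coupling, then para-C-alkylation of the resulting 2,6-dimethoxyphenoxide. This cuts the C(spiro)–CH2 bond and traces the aryl–C(spiro) bond back to a Suzuki biaryl bond, giving bromo-tosylate 9 and boronate 10.
2. 9 ⇐ diol 7 ⇐ γ-lactone 6. The benzylic C–O and both methyl-bearing centres are stored in one five-membered ring.
3. 6 ⇐ α-methylene lactone 4 (C3 set by hydrogenation, then thermodynamic epimerization) ⇐ aldehyde 1 + crotyl donor 2 (Ir-catalysed asymmetric 2-(alkoxycarbonyl)crotylation with lactonization).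
4. Ring order: a temporary γ-butyrolactone first (step 1, opened in step 3); then, in the last operation, the benzo-fused seven-membered ring is closed and the phenol ring becomes the spiro-linked cyclohexadienone in the same flask.

Assumption: crotyl donor 2 is bought (otherwise it is one acetylation from the commercial Baylis–Hillman alcohol), and the ligand enantiomer named in step 1 is the one that gives the 5R lactone, to be confirmed on the first run.

## Route

Step 1
Reactants: 1 2-bromo-3,4,5-trimethoxybenzaldehyde; 2 methyl 3-acetoxy-2-methylidenebutanoate (racemic)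
Product: 4 (4S,5R)-5-(2-bromo-3,4,5-trimethoxyphenyl)-4-methyl-3-methylideneoxolan-2-one, via hydroxy ester 3 (not isolated)
Conditions: [Ir(cod)Cl]2 (2.5 mol%), (R)-SEGPHOS (5 mol%), 4-cyano-3-nitrobenzoic acid (10 mol%), Cs2CO3 (20 mol%), i-PrOH (2 equiv), THF, 80 °C; then TsOH·H2O (cat.), rt
Reagents that add atoms: none
Why: Iridium-catalysed transfer-hydrogenative carbonyl 2-(alkoxycarbonyl)crotylation then lactonization; the tiglate-like σ-allyl iridium (methyl cis to CH2–Ir) adds through a closed chair transition state to give the syn adduct, hence the 4,5-cis lactone, and the chiral bisphosphine fixes the absolute configuration of C5 and C4 together.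

Step 2
Reactants: 4 (4S,5R)-5-(2-bromo-3,4,5-trimethoxyphenyl)-4-methyl-3-methylideneoxolan-2-one
Product: 6 (3S,4S,5R)-5-(2-bromo-3,4,5-trimethoxyphenyl)-3,4-dimethyloxolan-2-one, via all-cis lactone 5 (not isolated)
Conditions: H2 (1 atm), RhCl(PPh3)3 (5 mol%), PhH/EtOH, rt; then DBU (0.3 equiv), PhMe, 60 °C
Reagents that add atoms: none
Why: Homogeneous (Wilkinson) hydrogenation adds H2 to the exocyclic alkene from the face opposite the C4 and C5 substituents without touching the aryl bromide, and DBU then epimerizes the acidic C3 centre to the more stable 3,4-trans isomer (thermodynamic control).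

Step 3
Reactants: 6 (3S,4S,5R)-5-(2-bromo-3,4,5-trimethoxyphenyl)-3,4-dimethyloxolan-2-one
Product: 7 (1R,2S,3S)-1-(2-bromo-3,4,5-trimethoxyphenyl)-2,3-dimethylbutane-1,4-diol
Conditions: LiBH4, THF, 0 °C to rt
Reagents that add atoms: none
Why: Hydride reduction of the lactone to the 1,4-diol; no stereocentre is touched and the aryl bromide survives.

Step 4
Reactants: 7 (1R,2S,3S)-1-(2-bromo-3,4,5-trimethoxyphenyl)-2,3-dimethylbutane-1,4-diol
Product: 9 (1R,2S,3S)-1-(2-bromo-3,4,5-trimethoxyphenyl)-2,3-dimethyl-4-(tosyloxy)butyl acetate, via hydroxy tosylate 8 (not isolated)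
Conditions: TsCl (1.05 equiv), Et3N, Me3N·HCl (cat.), CH2Cl2, −10 °C; then Ac2O, DMAP, 0 °C
Reagents that add atoms: p-toluenesulfonyl chloride Cc1ccc(cc1)S(Cl)(=O)=O; acetic anhydride CC(=O)OC(C)=O
Why: Primary-selective sulfonylation (the secondary benzylic OH is shielded by the ortho-bromoaryl group and the α-branch) followed at once by DMAP-catalysed acetylation, which caps the secondary OH before it can displace the tosylate to form a tetrahydrofuran.

Step 5
Reactants: 9 (1R,2S,3S)-1-(2-bromo-3,4,5-trimethoxyphenyl)-2,3-dimethyl-4-(tosyloxy)butyl acetate; 10 2,6-dimethoxy-4-(4,4,5,5-tetramethyl-1,3,2-dioxaborolan-2-yl)phenol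
Product: 12 (7R,8S,9R)-2,3,4,3',5'-pentamethoxy-7,8-dimethyl-4'-oxo-6,7,8,9-tetrahydrospiro[benzo[7]annulene-5,1'-cyclohexa[2,5]diene]-9-yl acetate, via biaryl phenol 11 (not isolated)
Conditions: Pd(OAc)2 (5 mol%), SPhos (10 mol%), K3PO4, PhMe/H2O (20:1), 70 °C; then DMF (to 0.01 M), Cs2CO3, 80 °C
Reagents that add atoms: none
Why: Proposed new method: Suzuki–Miyaura coupling at the hindered C–Br bond gives the 4-aryl-2,6-dimethoxyphenol, whose phenoxide cannot reach the primary tosylate through oxygen and has both ortho carbons substituted, so under dilution it attacks through its para carbon (SN2 at CH2OTs), closing the seven-membered ring and turning the phenol into the spiro dienone; the closest known reaction types are Suzuki biaryl coupling and Winstein-type (Ar1-n) phenoxide alkylative dearomatization to spirodienones, and no stereocentre is formed because the spiro carbon carries two identical ring arms.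

## Compound list

1 | 2-bromo-3,4,5-trimethoxybenzaldehyde | COc1cc(C=O)c(Br)c(OC)c1OC | starting material
2 | methyl 3-acetoxy-2-methylidenebutanoate (racemic) | C=C(C(=O)OC)C(C)OC(C)=O | starting material
3 | methyl (3S,4R)-4-(2-bromo-3,4,5-trimethoxyphenyl)-4-hydroxy-3-methyl-2-methylidenebutanoate | COC(=O)C(=C)[C@H](C)[C@@H](O)c1cc(OC)c(OC)c(OC)c1Br | intermediate
4 | (4S,5R)-5-(2-bromo-3,4,5-trimethoxyphenyl)-4-methyl-3-methylideneoxolan-2-one | O=C1C(=C)[C@H](C)[C@@H](O1)c2cc(OC)c(OC)c(OC)c2Br | intermediate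
5 | (3R,4S,5R)-5-(2-bromo-3,4,5-trimethoxyphenyl)-3,4-dimethyloxolan-2-one (all-cis) | O=C1[C@H](C)[C@H](C)[C@@H](O1)c2cc(OC)c(OC)c(OC)c2Br | intermediate
6 | (3S,4S,5R)-5-(2-bromo-3,4,5-trimethoxyphenyl)-3,4-dimethyloxolan-2-one (3,4-trans, 4,5-cis) | O=C1[C@@H](C)[C@H](C)[C@@H](O1)c2cc(OC)c(OC)c(OC)c2Br | intermediate
7 | (1R,2S,3S)-1-(2-bromo-3,4,5-trimethoxyphenyl)-2,3-dimethylbutane-1,4-diol | OC[C@@H](C)[C@H](C)[C@@H](O)c1cc(OC)c(OC)c(OC)c1Br | intermediate
8 | (2S,3S,4R)-4-(2-bromo-3,4,5-trimethoxyphenyl)-4-hydroxy-2,3-dimethylbutyl 4-methylbenzenesulfonate | Cc1ccc(cc1)S(=O)(=O)OC[C@@H](C)[C@H](C)[C@@H](O)c1cc(OC)c(OC)c(OC)c1Br | intermediate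
9 | (1R,2S,3S)-1-(2-bromo-3,4,5-trimethoxyphenyl)-2,3-dimethyl-4-(tosyloxy)butyl acetate | Cc1ccc(cc1)S(=O)(=O)OC[C@@H](C)[C@H](C)[C@@H](OC(C)=O)c1cc(OC)c(OC)c(OC)c1Br | intermediate
10 | 2,6-dimethoxy-4-(4,4,5,5-tetramethyl-1,3,2-dioxaborolan-2-yl)phenol | COc1cc(cc(OC)c1O)B1OC(C)(C)C(C)(C)O1 | starting material
11 | (1R,2S,3S)-1-(4'-hydroxy-3',4,5,5',6-pentamethoxy-[1,1'-biphenyl]-2-yl)-2,3-dimethyl-4-(tosyloxy)butyl acetate | Cc1ccc(cc1)S(=O)(=O)OC[C@@H](C)[C@H](C)[C@@H](OC(C)=O)c1cc(OC)c(OC)c(OC)c1-c1cc(OC)c(O)c(OC)c1 | intermediate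
12 | (7R,8S,9R)-2,3,4,3',5'-pentamethoxy-7,8-dimethyl-4'-oxo-6,7,8,9-tetrahydrospiro[benzo[7]annulene-5,1'-cyclohexa[2,5]diene]-9-yl acetate | COC1=CC2(C=C(OC)C1=O)C[C@@H](C)[C@H](C)[C@@H](OC(C)=O)c1cc(OC)c(OC)c(OC)c12 | target

## Step count and risk

Total step count: 5. Longest linear sequence: 5 (1 → 4 → 6 → 7 → 9 → 12).

Steps most likely to fail, each with a fallback:

Step 5 (seven-membered ring closure through the phenoxide para carbon). If C-alkylation fails, the ring is closed at the aryl–C(spiro) bond instead. The fallback sets out from 9 and returns at 12. Tosylate 9 is displaced with lithium bis[4-(tert-butyldimethylsilyloxy)-3,5-dimethoxyphenyl]cuprate (THF, −40 °C) to give the silyl-protected bromo diarylbutane F1. Buffered TBAF/AcOH then frees the phenolic bromo diarylbutane F2. A palladium-catalysed intramolecular arylative dearomatization of the phenol (Pd2(dba)3, bulky biaryl phosphine, K2CO3, dioxane, 100 °C) gives 12.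

Step 1 (diastereo- and enantioselectivity of the Ir crotylation on a hindered, electron-rich aldehyde). The fallback sets out from 1 and returns at 6. Brown (Z)-crotylboration of 1 with (Z)-crotyl-B(Ipc)2 (THF, −78 °C, oxidative work-up) gives the syn homoallylic alcohol F3. Rhodium-catalysed hydroformylation, steered to the internal alkene carbon by a reversibly bound phosphinite scaffolding ligand (Rh(acac)(CO)2, CO/H2), gives the lactol F4. Oxidation (TEMPO, PhI(OAc)2) and DBU equilibration of C3 give lactone 6.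

Step 4 (selectivity of the tosylation and tetrahydrofuran formation from the hydroxy tosylate). The fallback differentiates the two hydroxyls with a protecting group; it sets out from 7 and returns at 9. TBSCl/imidazole at −20 °C silylates only the primary OH to give the silyl ether alcohol F5. Ac2O/DMAP gives the silyl ether acetate F6. HF·pyridine frees the primary alcohol acetate F7, which is tosylated (TsCl, pyridine, 0 °C) to 9.

Further compounds

F1 | step 5 | (1R,2S,3R)-1-(2-bromo-3,4,5-trimethoxyphenyl)-4-[4-(tert-butyldimethylsilyloxy)-3,5-dimethoxyphenyl]-2,3-dimethylbutyl acetate | CC(C)(C)[Si](C)(C)Oc1c(OC)cc(cc1OC)C[C@@H](C)[C@H](C)[C@@H](OC(C)=O)c1cc(OC)c(OC)c(OC)c1Br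
F2 | step 5 | (1R,2S,3R)-1-(2-bromo-3,4,5-trimethoxyphenyl)-4-(4-hydroxy-3,5-dimethoxyphenyl)-2,3-dimethylbutyl acetate | COc1cc(cc(OC)c1O)C[C@@H](C)[C@H](C)[C@@H](OC(C)=O)c1cc(OC)c(OC)c(OC)c1Br
F3 | step 1 | (1R,2S)-1-(2-bromo-3,4,5-trimethoxyphenyl)-2-methylbut-3-en-1-ol | C=C[C@H](C)[C@@H](O)c1cc(OC)c(OC)c(OC)c1Br
F4 | step 1 | (4S,5R)-5-(2-bromo-3,4,5-trimethoxyphenyl)-3,4-dimethyloxolan-2-ol (mixture at C2 and C3) | OC1C(C)[C@H](C)[C@@H](O1)c2cc(OC)c(OC)c(OC)c2Br
F5 | step 4 | (1R,2S,3S)-1-(2-bromo-3,4,5-trimethoxyphenyl)-4-(tert-butyldimethylsilyloxy)-2,3-dimethylbutan-1-ol | CC(C)(C)[Si](C)(C)OC[C@@H](C)[C@H](C)[C@@H](O)c1cc(OC)c(OC)c(OC)c1Br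
F6 | step 4 | (1R,2S,3S)-1-(2-bromo-3,4,5-trimethoxyphenyl)-4-(tert-butyldimethylsilyloxy)-2,3-dimethylbutyl acetate | CC(C)(C)[Si](C)(C)OC[C@@H](C)[C@H](C)[C@@H](OC(C)=O)c1cc(OC)c(OC)c(OC)c1Br
F7 | step 4 | (1R,2S,3S)-1-(2-bromo-3,4,5-trimethoxyphenyl)-4-hydroxy-2,3-dimethylbutyl acetate | OC[C@@H](C)[C@H](C)[C@@H](OC(C)=O)c1cc(OC)c(OC)c(OC)c1Br
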